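Before charging these flasks for a hold of 3.0 min, choose what to rank them on: the charge ratio or the temperature.

| flask | substrate | precatalyst | temperature | remark | time |
|---|---|---|---|---|---|
| larch | 12 mM | 6.7 µM | 35 °C | run made earlier |  |
| oak | 12 mM | 14 µM | 60 °C | run made earlier |  |
| cedar | 12 mM | 18 µM | 35 °C | run made earlier |  |
| birch | 9.3 mM | 12 µM | 60 °C | run made earlier |  |
| west | 12 mM | 12 µM | 55 °C |  | 3.0 min |
| south-west | 12 mM | 25 µM | 40 °C |  | 3.0 min |
| north-west | 20 mM | 12 µM | 55 °C |  | 3.0 min |
| east | 12 mM | 12 µM | 40 °C |  | 3.0 min |
| north | 4.0 mM | 20 µM | 40 °C |  | 3.0 min |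
| north-east | 25 mM | 8.0 µM | 80 °C |  | 3.0 min |

| run | time / s | target / % |
|---|---|---|
| larch | 10.0 | 0 |
| larch | 20.0 | 0 |
| larch | 40.0 | 0 |
| larch | 60.0 | 0 |
| larch | 120 | 0.8 |
| oak | 10.0 | 2.2 |
| oak | 15.0 | 4.2 |
| oak | 20.0 | 7.1 |
| oak | 40.0 | 24.8 |
| cedar | 25.0 | 0 |
| cedar | 50.0 | 0.3 |
| cedar | 80.0 | 1.1 |
| cedar | 90.0 | 1.7 |
| cedar | 120 | 2.7 |
| birch | 10.0 | 1.8 |
| birch | 20.0 | 7.1 |
| birch | 30.0 | 15.1 |
| birch | 40.0 | 24.2 |

(standard deviation of a reading: 0.3 percentage points)

1. the flasks by amount of target, in percent of the substrate charged, highest first, at 3.0 min (west / south-west / north-west / east / north / north-east)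
2. the amount of target, in percent of the substrate charged of the flask you put first, at 3.0 min
3. the amount of target, in percent of the substrate charged of the flask you put last, at 3.0 min



Count turnovers. East and west each ask 1000 of every catalyst charged; that figure, charged substrate over charged precatalyst, is the turnovers needed. Target as a share of the substrate charged, multiplied by it, gives the turnovers done, the turnover number.

The first chemist ranks on need. North needs 200, south-west 480, north-west 1670 and north-east 3130, so in her view north leads and north-east trails.

The second chemist reads turnovers done from the runs. At 35 °C and 120 s, cedar shows 18.0 and larch 14.3, a rough reading, although their precatalyst charges are 18 µM and 6.7 µM. Oak at 60 °C shows 213 by 40.0 s, more turnovers in less time than cedar. So he says the count done follows temperature, and he backs north-east, hotter than the others, despite its need.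

The forecast stands on his side, by its own rate reckoning: north-east > west > north-west > north > south-west > east, with 97% at the top and 10% at the bottom. It adds: “North versus south-west is a close call.”

The simulation gives north-east > west > north-west > north > south-west > east, with >99.9% in north-east and 10.6% in east.

    catalyst intermediate B → free catalyst + target (k = 5.00 s⁻¹, Ea = 82.0 kJ mol⁻¹)
    precatalyst → free catalyst (k = 0.00220 s⁻¹, Ea = 100 kJ mol⁻¹)
    substrate + free catalyst → catalyst intermediate A (k = 1300 M⁻¹ s⁻¹, Ea = 45.0 kJ mol⁻¹)
    catalyst intermediate A → catalyst intermediate B (k = 36.0 s⁻¹, Ea = 62.0 kJ mol⁻¹)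
    (constants at 40 °C)

The first chemist keeps flasks at one temperature: at 40 °C, north at 33.9% beats south-west at 21.8%, and south-west beats east, in order of need. East and west share 1000 turnovers needed, yet east has done 106 and west 872. South-west has done 104, about the same as east. East falls short because of the hour of reading: with the reading taken ten times later, at 30.0 min, east holds 100% target.

(All runs come from a simulation for substances that don't exist; the scatter is artificial.)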